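**Retrosynthetic overview**
1. Target 13 ⇐ global desilylation of the tetra-TBS (2R,3R)-flavan-3-yl ferulate 12. Benzyl ethers are avoided throughout because hydrogenolysis would reduce the cinnamate C=C.
2. 12 ⇐ the only ring-forming step, done last: the C-ring (O1–C2 bond and C2–H) is closed by a cis-selective reductive oxa-cyclisation of the acyclic α-feruloyloxy ketone 11. The ester is already in place, so no late acylation of a hindered axial 3-OH is needed.
3. 11 ⇐ Steglich esterification of α-hydroxy ketone 8 with TBS-ferulic acid 10; 8 ⇐ B-ring aryllithium (from 7) + Weinreb amide 5.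
4. 5 ⇐ A-ring aryl copper/Grignard (from 2) + methyl (R)-glycidate 3. This forms C4–C4a and takes C3 from the chiral pool.
5. Ring order: A and B rings are bought as arenes; the pyran C-ring is formed last, with C2 set from C3.

Assumption: 5-bromobenzene-1,2,3-triol (6) is purchased; if unavailable it is one step (BBr3) from commercial 5-bromo-1,2,3-trimethoxybenzene.

**Route**

Step 1
Reactants: 1 phloroglucinol
Product: 2 1,3,5-tris(methoxymethoxy)benzene
Conditions: NaH, MOMCl, DMF, 0 °C → rt
Reagents that add atoms: chloromethyl methyl ether (MOMCl), COCCl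
Why: Williamson-type O-alkylation of the triphenoxide; MOM is chosen because it directs ortho-lithiation in step 2 and is cleaved by the Lewis acid used in step 8.

Step 2
Reactants: 2 1,3,5-tris(methoxymethoxy)benzene; 3 methyl (R)-glycidate
Product: 4 methyl (2R)-2-hydroxy-3-[2,4,6-tris(methoxymethoxy)phenyl]propanoate
Conditions: n-BuLi, THF, 0 °C; MgBr2·OEt2; CuI (10 mol %), then 3, −40 → −20 °C
Reagents that add atoms: none (both partners are numbered reactants)
Why: Directed ortho-metalation (all three ring C–H are equivalent) followed by Cu-catalysed Grignard SN2 opening of the glycidate at the terminal CH2; the C2 stereocentre is not touched, so (R) is carried over unchanged.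

Step 3
Reactants: 4
Product: 5 (2R)-2-hydroxy-N-methoxy-N-methyl-3-[2,4,6-tris(methoxymethoxy)phenyl]propanamide
Conditions: MeNH(OMe)·HCl, i-PrMgCl, THF, −20 → 0 °C
Reagents that add atoms: N,O-dimethylhydroxylamine hydrochloride, CNOC.Cl
Why: Weinreb amide formation by magnesium-amide aminolysis of the ester; the α-centre sits as its magnesium alkoxide, which suppresses enolisation.

Step 4
Reactants: 6 5-bromobenzene-1,2,3-triol
Product: 7 5-bromo-1,2,3-tris(tert-butyldimethylsilyloxy)benzene
Conditions: TBSCl, imidazole, DMAP (cat.), DMF, 50 °C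
Reagents that add atoms: tert-butyldimethylsilyl chloride (TBSCl), CC(C)(C)[Si](C)(C)Cl
Why: Standard phenol silylation; aryl TBS ethers survive ArLi, TMSOTf/Et3SiH and DMAP, and come off with fluoride without affecting the cinnamate.

Step 5
Reactants: 7; 5
Product: 8 (2R)-2-hydroxy-1-[3,4,5-tris(tert-butyldimethylsilyloxy)phenyl]-3-[2,4,6-tris(methoxymethoxy)phenyl]propan-1-one
Conditions: 7, n-BuLi, THF, −78 °C; then 5 (pre-treated with 1 equiv i-PrMgCl), −78 → 0 °C; aq. NH4Cl
Reagents that add atoms: none
Why: Li–Br exchange then Weinreb ketone synthesis; the chelated tetrahedral intermediate prevents over-addition and the α-alkoxide prevents enolisation, so C3 stays (R) (the aryllithium has no ortho-silyloxy group, so no retro-Brook shift).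

Step 6
Reactants: 9 (E)-ferulic acid
Product: 10 (E)-3-[4-(tert-butyldimethylsilyloxy)-3-methoxyphenyl]prop-2-enoic acid
Conditions: TBSCl, imidazole, DMF, rt; then AcOH/THF/H2O, rt
Reagents that add atoms: TBSCl, CC(C)(C)[Si](C)(C)Cl
Why: Bis-silylation followed by selective hydrolysis of the labile silyl ester under mild acid, which leaves the aryl silyl ether intact.

Step 7
Reactants: 8; 10
Product: 11 (2R)-1-oxo-1-[3,4,5-tris(tert-butyldimethylsilyloxy)phenyl]-3-[2,4,6-tris(methoxymethoxy)phenyl]propan-2-yl (E)-3-[4-(tert-butyldimethylsilyloxy)-3-methoxyphenyl]prop-2-enoate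
Conditions: EDC·HCl, DMAP (0.2 equiv), CH2Cl2, 0 °C
Reagents that add atoms: none
Why: Steglich esterification of an unhindered acyclic secondary alcohol; DMAP is far too weak a base to enolise the α-acyloxy ketone at 0 °C, so C3 is retained.

Step 8 (key step)
Reactants: 11
Product: 12 (2R,3R)-5,7-dihydroxy-2-[3,4,5-tris(tert-butyldimethylsilyloxy)phenyl]-3,4-dihydro-2H-chromen-3-yl (E)-3-[4-(tert-butyldimethylsilyloxy)-3-methoxyphenyl]prop-2-enoate (2,3-cis)
Conditions: TMSOTf (4 equiv), Et3SiH (10 equiv), CH2Cl2 (0.02 M), −78 → −20 °C; Et3N/MeOH quench, then citric acid/MeOH–H2O (hydrolyses ArOTMS)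
Reagents that add atoms: none (Et3SiH delivers only H)
Why: Proposed new method: TMSOTf ionises the three aryl MOM acetals to ArOTMS (the MeO=CH2+ by-product is reduced by Et3SiH to Me2O), and an ortho silyl ether (the two are equivalent by symmetry) adds to the activated ketone to give the 2-aryl-chroman-2-ylium oxocarbenium ion. A1,2 strain with the coplanar B-ring holds the C3 ester pseudo-axial, so Et3SiH attacks axially and anti to it, which sets C2 as (R) and gives the 2,3-cis product (attack on a participating dioxolenium ion with inversion gives the same result); C3 is not touched. The closest known chemistry is the TMSOTf/Et3SiH reductive etherification of o-hydroxyaryl α-acyloxy ketones to 2,3-cis-flavan-3-yl esters, and Et3SiH/Lewis-acid reduction of 1-C-aryl ketose hemiketals bearing 2-O-acyl groups; the in-situ MOM unmasking is the untested part.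

Step 9
Reactants: 12
Product: 13 epigallocatechin-3-O-ferulate, (2R,3R)
Conditions: HF·pyridine, pyridine/THF, 0 °C → rt; reverse-phase purification under Ar
Reagents that add atoms: none
Why: Fluoride-mediated cleavage of the four aryl silyl ethers under slightly acidic, non-reducing conditions, which spares the cinnamate alkene and ester and avoids base-induced C2 epimerisation or pyrogallol oxidation.

**Compound list**
1 | phloroglucinol | Oc1cc(O)cc(O)c1 | starting material
2 | 1,3,5-tris(methoxymethoxy)benzene | COCOc1cc(OCOC)cc(OCOC)c1 | intermediate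
3 | methyl (R)-glycidate | COC(=O)[C@H]1CO1 | starting material
4 | methyl (2R)-2-hydroxy-3-[2,4,6-tris(methoxymethoxy)phenyl]propanoate | COC(=O)[C@H](O)Cc1c(OCOC)cc(OCOC)cc1OCOC | intermediate
5 | (2R)-2-hydroxy-N-methoxy-N-methyl-3-[2,4,6-tris(methoxymethoxy)phenyl]propanamide | CON(C)C(=O)[C@H](O)Cc1c(OCOC)cc(OCOC)cc1OCOC | intermediate
6 | 5-bromobenzene-1,2,3-triol | Oc1cc(Br)cc(O)c1O | starting material
7 | 5-bromo-1,2,3-tris(tert-butyldimethylsilyloxy)benzene | CC(C)(C)[Si](C)(C)Oc1cc(Br)cc(O[Si](C)(C)C(C)(C)C)c1O[Si](C)(C)C(C)(C)C | intermediate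
8 | (2R)-2-hydroxy-1-[3,4,5-tris(TBSO)phenyl]-3-[2,4,6-tris(MOMO)phenyl]propan-1-one | O=C(c1cc(O[Si](C)(C)C(C)(C)C)c(O[Si](C)(C)C(C)(C)C)c(O[Si](C)(C)C(C)(C)C)c1)[C@H](O)Cc1c(OCOC)cc(OCOC)cc1OCOC | intermediate
9 | (E)-ferulic acid | COc1cc(/C=C/C(=O)O)ccc1O | starting material
10 | (E)-4-O-TBS-ferulic acid | COc1cc(/C=C/C(=O)O)ccc1O[Si](C)(C)C(C)(C)C | intermediate
11 | (2R)-1-oxo-1-[3,4,5-tris(TBSO)phenyl]-3-[2,4,6-tris(MOMO)phenyl]propan-2-yl (E)-4-O-TBS-ferulate | O=C(c1cc(O[Si](C)(C)C(C)(C)C)c(O[Si](C)(C)C(C)(C)C)c(O[Si](C)(C)C(C)(C)C)c1)[C@H](OC(=O)/C=C/c1ccc(O[Si](C)(C)C(C)(C)C)c(OC)c1)Cc1c(OCOC)cc(OCOC)cc1OCOC | intermediate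
12 | (2R,3R)-5,7-dihydroxy-2-[3,4,5-tris(TBSO)phenyl]chroman-3-yl (E)-4-O-TBS-ferulate | COc1cc(/C=C/C(=O)O[C@@H]2Cc3c(O)cc(O)cc3O[C@@H]2c2cc(O[Si](C)(C)C(C)(C)C)c(O[Si](C)(C)C(C)(C)C)c(O[Si](C)(C)C(C)(C)C)c2)ccc1O[Si](C)(C)C(C)(C)C | intermediate
13 | epigallocatechin-3-O-ferulate, (2R,3R) | COc1cc(/C=C/C(=O)O[C@@H]2Cc3c(O)cc(O)cc3O[C@@H]2c2cc(O)c(O)c(O)c2)ccc1O | target

**Totals**
Total steps: 9. Longest linear sequence: 7 (steps 1, 2, 3, 5, 7, 8, 9, from phloroglucinol).

**Three steps most likely to fail**
1. Step 8 (tandem MOM unmasking and reductive oxa-cyclisation). Risks: cis/trans leakage; erosion at C3 through reversible loss of H3 to the 3-acyloxy-flav-2-ene; over-reduction by C2–O1 cleavage; C-alkylation of the A-ring by MOM-derived cations. Fallback: abandon the cationic closure. Reduce ketol 8 under chelation control (Zn(BH4)2) to the anti-diol, protect O3 as a non-participating silyl ether (selective protection is an extra unproven step), unmask one A-ring phenol, and close O1–C2 by invertive intramolecular Mitsunobu etherification (SN2 at the benzylic carbinol gives 2,3-cis). Then install the ferulate late on the cis-3-ol.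
2. Step 2 (Cu-catalysed opening of methyl glycidate by a di-ortho-substituted aryl Grignard). Risks: sluggish opening or competing attack on the ester. Fallback: make 4 by catalysis instead of chiral pool. Formylate the aryllithium with DMF, run an HWE with methyl 2-acetoxy-2-(dimethoxyphosphoryl)acetate to the (Z)-enol acetate, hydrogenate with Rh-DuPhos to the (R)-α-acetoxy ester, and methanolyse to 4.
3. Step 5 (aryllithium addition to the unprotected α-hydroxy Weinreb amide). Risks: incomplete addition or partial racemisation of the ketol. Fallback: base-free ketone synthesis with the ester already installed. Convert 4 to the acid, feruloylate with 10, form the S-aryl thioester, and run a Liebeskind–Srogl coupling (Pd/CuTC) with 3,4,5-tris(TBSO)phenylboronic acid to reach 11 directly.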